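73.5% of the substrate still stands in the south run at 20.0 h, yet from 12.0 h on the target stays within its scatter. The south-east run is still rising at its last reading, 6.5%, so it shows no plateau.

| flask | substrate | coupling partner | free catalyst | temperature | remark | time |
|---|---|---|---|---|---|---|
| south | 0.50 M | 0.25 M | 25 mM | 25 °C | the very flask that is asked about, followed so far |  |
| south-east | 0.50 M | 0.25 M | 12 mM | 31 °C | run made earlier |  |
| flask | 0.50 M | 0.250 M | 25 mM | 25 °C |  | 20 h |

south run (percent of the substrate charged)

| time / h | target / % | substrate / % |
|---|---|---|
| 3.00 | 15.9 | 79.1 |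
| 6.00 | 19.4 | 75.9 |
| 10.0 | 21.0 | 73.8 |
| 12.0 | 21.3 | 73.8 |
| 15.0 | 21.6 | 73.5 |
| 20.0 | 21.4 | 73.5 |

south-east run (percent of the substrate charged)

| time / min | target / % | substrate / % |
|---|---|---|
| 6.00 | 0.3 | 98.0 |
| 15.0 | 2.0 | 96.8 |
| 30.0 | 4.2 | 95.1 |
| 50.0 | 4.5 | 92.8 |
| 60.0 | 5.7 | 92.5 |
| 80.0 | 6.5 | 90.8 |

(scatter of a reading: 0.3 percentage points)

- teal: at 20 h take out 90% of the target then present, then wait 6.0 h
- ochre: change nothing and wait 6.0 h more
- amber: at 20 h add free catalyst, 100% of the amount charged, then wait 6.0 h
- blue: at 20 h add coupling partner, 100% of the amount charged, then wait 6.0 h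
- grey: at 20 h raise the temperature by 20 K, then wait 6.0 h

- removed target is counted in
- the numbers in the tables scatter by 0.3 percentage points (one standard deviation)
- additions bring no volume worth counting

- target, in percent of the substrate first charged, at 20 h
- the option that brings most further target ("none" if no option brings more than 2 percentage points) (teal / ochre / amber / blue / grey / none)
- target present, with what was taken out counted in, in percent of the substrate first charged, after amber
- target present, with what was taken out counted in, in percent of the substrate first charged, after blue

The catalyst charge of the south run is a fraction of the substrate charge, and the plateau is read from the last two readings: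

plateau = 21.5%, catalyst fraction = 5.00%

N = plateau / catalyst fraction = 4.30

This N is the turnover number, the target made per catalyst charged before that catalyst stops working. The gap to the plateau gives the clock:

k = ln(gap at 3.00 h / gap at 6.00 h) / elapsed time = 0.327 /h

The gap falls a power of ten every 7.04 h. At 20 h it is 0.022 percentage points, less than the 2 points that counts. So this reckoning puts the flask at its plateau, and of the options, amber brings fresh catalyst while the others bring none.

Amber's bracket starts with a floor of 21.5% and a ceiling of 43.0%, the second charge making its full N. That ceiling is below the 50.0% that one coupling partner per target allows. To tighten it, the second charge is taken to run the south curve on a slower clock. In the south run substrate reads 73.5% of its charge at 20.0 h and, at one coupling partner per substrate gone, coupling partner stands at 47.0% of its own charge: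

rate follows substrate: 37.9%

rate follows substrate times partner: 32.1%

The forecast gives 21.5%, amber, 33.5% after amber and 21.6% after blue, on the ground that "The catalyst therefore dies". Its amber figure stands inside the bracket, above the lower edge of this reckoning and below the upper.

The flask gives 21.4%, amber as best with 14 points more, 35.4% after amber, inside the bracket, and 21.4% after blue.

    substrate + free catalyst ⇌ catalyst intermediate A (K = 3.20 /M, k = 27.0 /M/h, Ea = 70.0 kJ/mol, ΔH = −14.0 kJ/mol)
    coupling partner + catalyst intermediate A ⇌ catalyst intermediate B (K = 26.0 /M, k = 44.0 /M/h, Ea = 54.0 kJ/mol, ΔH = −17.0 kJ/mol)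
    catalyst intermediate B ⇌ by-product + catalyst intermediate C (K = 0.560 M, k = 29.0 /h, Ea = 76.0 kJ/mol, ΔH = −80.0 kJ/mol)
    catalyst intermediate C → catalyst intermediate D (k = 120 /h, Ea = 89.0 kJ/mol)
    catalyst intermediate D → free catalyst + target (k = 12.0 /h, Ea = 87.0 kJ/mol)
    target + catalyst intermediate C → spent catalyst A (k = 0.0270 /M/h, Ea = 62.0 kJ/mol)
    catalyst intermediate D → spent catalyst B (k = 2.80 /h, Ea = 100 kJ/mol)
    (constants at 25 °C)

In the flask at 1.20 h catalyst intermediate D goes to free catalyst + target 4.3 times as fast as to spent catalyst B, beside an N of 4.30 from the readings, and at 20.0 h spent catalyst B holds 99.9% of the catalyst. In the 6.0 h after amber the second charge makes 2.80 turnovers of that N. The neighbour flask with 0.20 M of substrate has 96.1% of its catalyst as spent catalyst B, so N gives 51.7% there, and it stands at 51.5%.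

(The numbers in the tables are simulated for an exercise; noise was put on by code.)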